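## The problem

The target (23) is an 8-O-4′ neolignan. Ring A (4-hydroxy-3-methoxyphenyl) carries the chain C7(OH)–C8(OAr)–C9H2OH. The oxygen on C8 is bonded to C4′ of ring B, which has methoxy groups on C3′ and C5′ and a hydroxymethyl carbon (C7′) on C1′.

No ring has to be built. The skeleton has one C–C junction (C1–C7) and one C–O junction (O–C4′). The second is the hard one, because it joins a secondary carbinol carbon to an aryl carbon blocked on both sides by methoxy groups.

The two adjacent stereocentres are 7R and 8S (erythro, anti in the zigzag drawing). C8 is a glycerate-type carbon that can be bought. Placed next to a C7 ketone, it can steer hydride through a metal chelate, so C8 should control C7 and not the reverse.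

C7–O is benzylic and para to an oxygen. It ionises in acid, loses hydride to quinone oxidants, and can leave through a quinone methide in base once the phenol is free. Each of these paths scrambles C7. The electron-rich rings also rule out electrophilic halogen, and the two benzylic alcohols make a late hydrogenolysis unattractive.

The feature that opens the plan is the substitution pattern around C4′. It bears the ether oxygen, sits between two oxygen-bearing ring carbons, and has the carbon substituent para to it. This 2-alkoxyresorcinol pattern is C2 of a cyclohexane-1,3-dione whose C5 carries the carbon substituent. C4′ can therefore start as the carbene carbon of a 2-diazo-1,3-dione, and the ether can be made by insertion into the C8 O–H bond without touching the C8–O bond.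

## Retrosynthesis

**23 from 22.** The last operation should only remove protecting groups, so the three Si–O bonds of 22 are cut. The di-tert-butylsilylene on O7/O9 and the triisopropylsilyl ether on the ring A phenol both fall to fluoride in one flask. A benzyl ether on the phenol was set aside: its hydrogenolysis would have to spare two benzylic alcohols and would cost an extra step. The forward reaction must be buffered so that the freed para-hydroxybenzyl alcohol does not form a quinone methide.

**22 from 21.** C7′ is taken back to the ester level (two C–H bonds cut). The ester is what the commercial dione carries, it offers no O–H to a carbenoid, and it acidifies the ring position next to it, which helps the aromatization. The forward step is a plain hydride reduction in the presence of silyl ethers.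

**21 from 14, through 20 and 15.** Ring B is taken out of the aromatic series. Two O–CH3 bonds and one ring unsaturation are removed, which leads to 14, the enol of a 2-alkoxycyclohexane-1,3-dione. Forward, the order is: methylate the enol (15), dehydrogenate to the phenol (20), methylate again (21).

- The usual dehydrogenating agents are excluded by the rest of the molecule. A quinone such as DDQ abstracts hydride from benzylic ethers of electron-rich arenes, and C7–H is such a position. Iodine in hot methanol generates HI, which would solvolyse the C7–O bond and the silylene.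
- The dehydrogenation is therefore done through the enolate: selenenylation, then selenoxide syn-elimination below room temperature.
- Whichever ring position takes the selenium, elimination and tautomerization lead to the same arene.
- The ester-bearing ring carbon, a stereocentre of no consequence in 13 to 19, becomes aromatic.

**14 from 10 and 12 (key cut, O–C4′).** The neighbouring cuts were weighed against this one:

- Displacement at C8 by a 2,6-dimethoxyphenol needs inversion at a hindered secondary carbon and invites elimination toward the aryl-conjugated enol ether.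
- Nucleophilic aromatic substitution has no activating group on ring B to work with.
- Metal-catalysed coupling of a secondary alcohol with a doubly ortho-substituted aryl halide is poor.

The carbenoid route makes the bond while C4′ is still an unhindered sp2 carbon between two ketones and leaves C8–O intact. The precursors are much simpler: 10 is a protected 1-arylglycerol with only C8–OH free, and 12 is a one-step derivative of a commercial dione. The forward reaction has to favour O–H insertion over Wolff ring contraction and over attack on ring A.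

**12 from 11.** The C=N2 bond is cut. Diazo transfer to the doubly activated methylene of 11 is routine.

**10 from 8, through 9.** The two Si–O bonds of the silylene are cut to give triol 9, and 9 is traced to acetonide 8. The silylene is chosen because it ties O7 and O9 in a six-membered ring in one step under basic conditions, leaves C8–OH equatorial and exposed, and comes off with fluoride at the end. The forward step has to close the six-membered ring in preference to the five-membered one.

**8 from 7.** The C7–H bond is cut. Ketone 7 has a single stereocentre, and a chelating hydride source should turn it into the anti alcohol. This is simpler and more predictable than building both centres at once.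

**7 from 2 and 4; 4 from 3; 2 from 1.** The C1–C7 bond is cut between an aryllithium and a Weinreb amide. Amide 4 comes in one step from glycerate ester 3, which supplies C8 in the S configuration. Bromide 2 is the silyl ether of phenol 1. The Weinreb amide is preferred to the aldehyde because it separates bond formation from stereocontrol and avoids a configurationally fragile glyceraldehyde.

## Roads not taken

**Alternative 1: [2,3]-Wittig rearrangement (cut at C7–C8).**

- Forward step: the ring A benzyl ether A2, an (R)-configured allylic ether with an E aryloxy enol ether terminus, would be deprotonated at the benzylic CH2 with n-BuLi. The carbanion would rearrange through a five-membered transition state to A1, forming C7–C8 as the allylic C–O bond breaks.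
- Merits: one step makes a C–C bond and both stereocentres from a single carbinol centre, and the hindered aryl ether is already in place as an enol ether. In stereochemical economy this is the better idea, and ring B needs no change of oxidation level.
- Weak points: A2 requires a geometrically pure E enol ether of a 2,6-dimethoxyphenol. The benzylic anion sits on an electron-rich ring, so ring lithiation next to the methoxy groups and the [1,2]-shift compete. The propenyl group of A1 then has to be cut down to C9H2OH by ozonolysis and reduction in the presence of two electron-rich arenes.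
- Comparison: the length is about the same. The chosen plan sets against it that its one uncertain event (the insertion into 10) comes after both stereocentres are fixed on simple compounds, and that no displacement or oxidative cleavage is needed near the arenes.

**Alternative 2: dynamic kinetic resolution of a keto ester (cut at C7–H, with C8 epimerizable).**

- Forward step: racemic keto ester A4 would be reduced with RuCl(p-cymene)(TsDPEN) and formic acid/triethylamine. One of the rapidly interconverting C8 enantiomers would be reduced to the anti hydroxy ester A3.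
- Merits: this is the shortest road, roughly half the length of the chosen one. The aryl ether is made by an easy displacement alpha to two carbonyl groups, one catalytic step sets both centres, and LiAlH4 would then reduce both esters at once.
- Weak points: the anti isomer is required, and the syn/anti sense of such reductions depends on catalyst and on the alpha substituent. It is not established for a bulky 2,6-dimethoxyaryloxy group. In A3, C8 is alpha to an ester and beta to a hydroxyl, so epimerization and retro-aldol cleavage threaten until the ester is reduced.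
- Comparison: it is clearly shorter. The chosen plan sets against it that absolute configuration is bought, relative configuration follows a well-understood chelate model, and C8 is never alpha to a carbonyl once the aryl ether exists.

**Alternative 3: asymmetric hydroboration of a Z enol ether (cut at C7–O and C8–H).**

- Forward step: IpcBH2 would add across C7=C8 of A6 with boron on C7 and hydrogen on C8. Trimethylamine N-oxide would then turn C7–B into C7–O with retention to give A5.
- Merits: syn addition to a Z alkene gives the erythro pair by geometry. Relative configuration is thus more secure than in a chelation-controlled reduction, and the route is shorter.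
- Weak points: the intermediate borane has boron on C7 and an aryloxy leaving group on C8, which is the arrangement for beta-elimination. Enantiofacial control by IpcBH2 on a trisubstituted aryl enol ether is untested. A6 must be made as a single geometric isomer.
- Comparison: the chosen plan has nothing as direct for relative configuration. It sets against this an absolute configuration that does not depend on reagent control, and no intermediate with a leaving group beta to a metal.

Key step: step 8

Remarks before the steps:

- Compounds 13 to 19 are carried as mixtures of the two epimers at the ester-bearing ring carbon, which becomes aromatic in 20. Enol 14 is drawn as one of two equivalent tautomers.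
- Shorthand in names: Q is the (4R,5S)-2,2-di-tert-butyl-4-[3-methoxy-4-(triisopropylsilyloxy)phenyl]-1,3,2-dioxasilinan-5-yl group. Q–OH is compound 10, and ring carbon 5 of Q is C8 of the target.

## Route

Step 1
Reactants: 1 4-bromo-2-methoxyphenol
Product: 2 (4-bromo-2-methoxyphenoxy)triisopropylsilane
Conditions: i-Pr3SiCl, imidazole, DMF, 23 °C
Reagents that add atoms: triisopropylsilyl chloride, CC(C)[Si](Cl)(C(C)C)C(C)C
Why: Silylation of the phenol with imidazole as base. The triisopropylsilyl ether tolerates n-BuLi, dilute acid, LiN(i-Pr)2 and K2CO3 and leaves with fluoride in the last step together with the silylene.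

Step 2
Reactants: 3 methyl (S)-2,2-dimethyl-1,3-dioxolane-4-carboxylate
Product: 4 (S)-N-methoxy-N,2,2-trimethyl-1,3-dioxolane-4-carboxamide
Conditions: MeNH(OMe)·HCl, i-PrMgCl, THF, −20 °C
Reagents that add atoms: N,O-dimethylhydroxylamine hydrochloride, CNOC.Cl
Why: Weinreb amide formation by aminolysis of the ester with the chloromagnesium amide made in the flask. At −20 °C addition to the ester should be faster than deprotonation of the alpha-alkoxy carbon, so the S centre is kept.

Step 3
Reactants: 2 (4-bromo-2-methoxyphenoxy)triisopropylsilane, 4 (S)-N-methoxy-N,2,2-trimethyl-1,3-dioxolane-4-carboxamide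
Product: 7 [(4S)-2,2-dimethyl-1,3-dioxolan-4-yl][3-methoxy-4-(triisopropylsilyloxy)phenyl]methanone, via aryllithium 5 (not isolated), via lithium hemiaminal 6 (not isolated)
Conditions: 2, n-BuLi, THF, −78 °C; then 4, −78 → −20 °C; aq. NH4Cl
Reagents that add atoms: none
Why: Bromine–lithium exchange followed by Weinreb ketone synthesis makes the C1–C7 bond. Aryllithium 5 adds once to 4 and the chelated adduct 6 lasts until the cold quench, so no tertiary alcohol forms and the ketone, whose C8–H is acidic, never meets base.

Step 4
Reactants: 7 [(4S)-2,2-dimethyl-1,3-dioxolan-4-yl][3-methoxy-4-(triisopropylsilyloxy)phenyl]methanone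
Product: 8 (R)-[(4S)-2,2-dimethyl-1,3-dioxolan-4-yl][3-methoxy-4-(triisopropylsilyloxy)phenyl]methanol
Conditions: Zn(BH4)2, Et2O, −40 °C
Reagents that add atoms: none
Why: Chelation-controlled (Cram chelate) reduction. Zinc bridges the ketone oxygen and the ring oxygen on C8, and hydride enters from the face of the five-membered chelate that carries C8–H, away from the C9 methylene. This sets C7 as R, anti (erythro) to the 8S centre.

Step 5
Reactants: 8 (R)-[(4S)-2,2-dimethyl-1,3-dioxolan-4-yl][3-methoxy-4-(triisopropylsilyloxy)phenyl]methanol
Product: 9 (1R,2S)-1-[3-methoxy-4-(triisopropylsilyloxy)phenyl]propane-1,2,3-triol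
Conditions: AcOH–H2O (4:1), 23 °C
Reagents that add atoms: none
Why: Acid-catalysed hydrolysis of a terminal isopropylidene acetal. Dilute acetic acid at room temperature should be mild enough that the benzylic C7–O bond, para to a silyloxy group (a weaker donor than alkoxy), does not ionise; the aryl silyl ether is stable to it.

Step 6
Reactants: 9 (1R,2S)-1-[3-methoxy-4-(triisopropylsilyloxy)phenyl]propane-1,2,3-triol
Product: 10 (4R,5S)-2,2-di-tert-butyl-4-[3-methoxy-4-(triisopropylsilyloxy)phenyl]-1,3,2-dioxasilinan-5-ol
Conditions: t-Bu2Si(OTf)2, 2,6-lutidine, DMF, −40 → 0 °C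
Reagents that add atoms: di-tert-butylsilyl bis(trifluoromethanesulfonate), CC(C)(C)[Si](OS(=O)(=O)C(F)(F)F)(OS(=O)(=O)C(F)(F)F)C(C)(C)C
Why: Silylene formation by double O-silylation. The bis-triflate should take the primary C9 hydroxyl first and then close onto C7–OH to the six-membered ring, which is favoured over the strained five-membered alternative and places aryl and hydroxyl both equatorial. Any five-membered isomer is hydrolytically labile and should revert to 9 on aqueous work-up; no acid is present, so C7 is safe.

Step 7
Reactants: 11 ethyl 3,5-dioxocyclohexane-1-carboxylate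
Product: 12 ethyl 4-diazo-3,5-dioxocyclohexane-1-carboxylate
Conditions: 4-acetamidobenzenesulfonyl azide, Et3N, MeCN, 0 → 23 °C
Reagents that add atoms: 4-acetamidobenzenesulfonyl azide, CC(=O)Nc1ccc(cc1)S(=O)(=O)N=[N+]=[N-]
Why: Regitz diazo transfer. The enolate of the 1,3-dione attacks the terminal nitrogen of the sulfonyl azide and the adduct fragments to the diazo dione and the sulfonamide.

Step 8
Reactants: 10 (4R,5S)-2,2-di-tert-butyl-4-[3-methoxy-4-(triisopropylsilyloxy)phenyl]-1,3,2-dioxasilinan-5-ol, 12 ethyl 4-diazo-3,5-dioxocyclohexane-1-carboxylate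
Product: 14 ethyl 3-hydroxy-5-oxo-4-(Q-oxy)cyclohex-3-ene-1-carboxylate, via 2-alkoxy-1,3-dione tautomer 13 (not isolated)
Conditions: Rh2(OAc)4 (2 mol %), ClCH2CH2Cl, 70 °C, slow addition of 12 (1.5 equiv)
Reagents that add atoms: none
Why: Rh2(OAc)4 should expel N2 from 12 to give an electrophilic rhodium carbenoid at the carbon between the two ketones; the C8 hydroxyl oxygen of 10 adds to it, the oxonium ylide undergoes a proton shift to the 2-alkoxy-1,3-dione 13, and 13 rests as enol 14. The closest known reaction type is the Rh2(OAc)4-catalysed O–H insertion of 2-diazocyclohexane-1,3-diones into simple primary and secondary alcohols. No ring is closed, and the only skeletal bond formed is O–C4′. No stereocentre is created: the C8–O bond is never broken and C7 meets neither acid nor base, so the 7R,8S pair from step 4 is carried through. The selectivity needed is O–H insertion ahead of Wolff ring contraction, attack on electron-rich ring A, and a second insertion into the acidic enol O–H of 14. The substrate offers a single hydroxyl, held equatorial on the silylene chair; slow addition keeps the carbenoid concentration low, only a modest excess of 12 is used, and unreacted 10 can be recovered.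

Step 9
Reactants: 14 ethyl 3-hydroxy-5-oxo-4-(Q-oxy)cyclohex-3-ene-1-carboxylate
Product: 15 ethyl 3-methoxy-5-oxo-4-(Q-oxy)cyclohex-3-ene-1-carboxylate
Conditions: TMSCHN2, PhMe–MeOH (4:1), 0 → 23 °C
Reagents that add atoms: trimethylsilyldiazomethane, C[Si](C)(C)C=[N+]=[N-]
Why: O-Methylation of a vinylogous acid by a diazomethane equivalent; the acidic enol protonates the reagent, methanol removes the silyl group, and the enolate oxygen is methylated. Carbon alkylation at the substituted ring carbon, the usual problem with MeI and base, is avoided; the dione is symmetric, so one constitutional isomer forms.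

Step 10
Reactants: 15 ethyl 3-methoxy-5-oxo-4-(Q-oxy)cyclohex-3-ene-1-carboxylate
Product: 20 ethyl 3-hydroxy-5-methoxy-4-(Q-oxy)benzoate, via lithium dienolate 16 (not isolated), via phenylselanyl ketone 17 (not isolated), via selenoxide 18 (not isolated), via cyclohexadienone 19 (not isolated)
Conditions: LiN(i-Pr)2 (1.1 equiv), THF, −78 °C; PhSeBr, −78 °C; then AcOH, 30% H2O2, 0 → 23 °C
Reagents that add atoms: none
Why: Alpha-selenenylation of the kinetic enolate followed by selenoxide syn-elimination and tautomerization of dienone 19 to the phenol. Selenenylation at either flanking position or at the ester carbon would lead to the same arene. No reagent present can abstract hydride from the benzylic C7–H as a quinone oxidant would.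

Step 11
Reactants: 20 ethyl 3-hydroxy-5-methoxy-4-(Q-oxy)benzoate
Product: 21 ethyl 3,5-dimethoxy-4-(Q-oxy)benzoate
Conditions: MeI, K2CO3, acetone, 45 °C
Reagents that add atoms: iodomethane, CI
Why: Williamson methylation of the only acidic hydroxyl. The aryl triisopropylsilyl ether and the silylene are stable to K2CO3 in dry acetone.

Step 12
Reactants: 21 ethyl 3,5-dimethoxy-4-(Q-oxy)benzoate
Product: 22 [3,5-dimethoxy-4-(Q-oxy)phenyl]methanol
Conditions: i-Bu2AlH, CH2Cl2, −78 → 0 °C
Reagents that add atoms: none
Why: Hydride reduction of the aryl ester to the benzylic alcohol. Silyl ethers and the aryl ether are inert to i-Bu2AlH at low temperature.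

Step 13
Reactants: 22 [3,5-dimethoxy-4-(Q-oxy)phenyl]methanol
Product: 23 (1R,2S)-1-(4-hydroxy-3-methoxyphenyl)-2-[4-(hydroxymethyl)-2,6-dimethoxyphenoxy]propane-1,3-diol
Conditions: Bu4NF, AcOH, THF, 0 → 23 °C
Reagents that add atoms: none
Why: Fluoride cleaves the three Si–O bonds (silylene and aryl silyl ether) in one operation. Acetic acid buffers the freed phenoxide so that it does not expel the C7 hydroxyl through a quinone methide; neither stereocentre is touched.

## Compound list

Q = (4R,5S)-2,2-di-tert-butyl-4-[3-methoxy-4-(triisopropylsilyloxy)phenyl]-1,3,2-dioxasilinan-5-yl.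

1 | 4-bromo-2-methoxyphenol | COc1cc(Br)ccc1O | starting material
2 | (4-bromo-2-methoxyphenoxy)triisopropylsilane | COc1cc(Br)ccc1O[Si](C(C)C)(C(C)C)C(C)C | intermediate
3 | methyl (S)-2,2-dimethyl-1,3-dioxolane-4-carboxylate | COC(=O)[C@@H]1COC(C)(C)O1 | starting material
4 | (S)-N-methoxy-N,2,2-trimethyl-1,3-dioxolane-4-carboxamide | CON(C)C(=O)[C@@H]1COC(C)(C)O1 | intermediate
5 | [3-methoxy-4-(triisopropylsilyloxy)phenyl]lithium (formed in the flask) | COc1cc([Li])ccc1O[Si](C(C)C)(C(C)C)C(C)C | intermediate
6 | lithium alkoxide of the tetrahedral adduct of 5 and 4, [(4S)-2,2-dimethyl-1,3-dioxolan-4-yl][methoxy(methyl)amino][3-methoxy-4-(triisopropylsilyloxy)phenyl]methanolate, new carbon unassigned (formed in the flask) | COc1cc(C(O[Li])(N(C)OC)[C@@H]2COC(C)(C)O2)ccc1O[Si](C(C)C)(C(C)C)C(C)C | intermediate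
7 | [(4S)-2,2-dimethyl-1,3-dioxolan-4-yl][3-methoxy-4-(triisopropylsilyloxy)phenyl]methanone | COc1cc(C(=O)[C@@H]2COC(C)(C)O2)ccc1O[Si](C(C)C)(C(C)C)C(C)C | intermediate
8 | (R)-[(4S)-2,2-dimethyl-1,3-dioxolan-4-yl][3-methoxy-4-(triisopropylsilyloxy)phenyl]methanol | COc1cc([C@@H](O)[C@@H]2COC(C)(C)O2)ccc1O[Si](C(C)C)(C(C)C)C(C)C | intermediate
9 | (1R,2S)-1-[3-methoxy-4-(triisopropylsilyloxy)phenyl]propane-1,2,3-triol | COc1cc([C@@H](O)[C@@H](O)CO)ccc1O[Si](C(C)C)(C(C)C)C(C)C | intermediate
10 | (4R,5S)-2,2-di-tert-butyl-4-[3-methoxy-4-(triisopropylsilyloxy)phenyl]-1,3,2-dioxasilinan-5-ol (Q–OH; aryl and hydroxyl trans) | COc1cc([C@H]2O[Si](C(C)(C)C)(C(C)(C)C)OC[C@@H]2O)ccc1O[Si](C(C)C)(C(C)C)C(C)C | intermediate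
11 | ethyl 3,5-dioxocyclohexane-1-carboxylate | CCOC(=O)C1CC(=O)CC(=O)C1 | starting material
12 | ethyl 4-diazo-3,5-dioxocyclohexane-1-carboxylate | CCOC(=O)C1CC(=O)C(=[N+]=[N-])C(=O)C1 | intermediate
13 | ethyl 3,5-dioxo-4-(Q-oxy)cyclohexane-1-carboxylate (diketo tautomer, formed in the flask) | COc1cc([C@H]2O[Si](C(C)(C)C)(C(C)(C)C)OC[C@@H]2OC3C(=O)CC(C(=O)OCC)CC3=O)ccc1O[Si](C(C)C)(C(C)C)C(C)C | intermediate
14 | ethyl 3-hydroxy-5-oxo-4-(Q-oxy)cyclohex-3-ene-1-carboxylate | COc1cc([C@H]2O[Si](C(C)(C)C)(C(C)(C)C)OC[C@@H]2OC3=C(O)CC(C(=O)OCC)CC3=O)ccc1O[Si](C(C)C)(C(C)C)C(C)C | intermediate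
15 | ethyl 3-methoxy-5-oxo-4-(Q-oxy)cyclohex-3-ene-1-carboxylate (two epimers at ring carbon 1) | COc1cc([C@H]2O[Si](C(C)(C)C)(C(C)(C)C)OC[C@@H]2OC3=C(OC)CC(C(=O)OCC)CC3=O)ccc1O[Si](C(C)C)(C(C)C)C(C)C | intermediate
16 | ethyl 5-(lithiooxy)-3-methoxy-4-(Q-oxy)cyclohexa-3,5-diene-1-carboxylate (formed in the flask) | COc1cc([C@H]2O[Si](C(C)(C)C)(C(C)(C)C)OC[C@@H]2OC3=C(OC)CC(C(=O)OCC)C=C3O[Li])ccc1O[Si](C(C)C)(C(C)C)C(C)C | intermediate
17 | ethyl 5-methoxy-3-oxo-2-(phenylselanyl)-4-(Q-oxy)cyclohex-4-ene-1-carboxylate (formed in the flask) | COc1cc([C@H]2O[Si](C(C)(C)C)(C(C)(C)C)OC[C@@H]2OC3=C(OC)CC(C(=O)OCC)C([Se]c4ccccc4)C3=O)ccc1O[Si](C(C)C)(C(C)C)C(C)C | intermediate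
18 | ethyl 2-(benzeneseleninyl)-5-methoxy-3-oxo-4-(Q-oxy)cyclohex-4-ene-1-carboxylate (formed in the flask) | COc1cc([C@H]2O[Si](C(C)(C)C)(C(C)(C)C)OC[C@@H]2OC3=C(OC)CC(C(=O)OCC)C([Se](=O)c4ccccc4)C3=O)ccc1O[Si](C(C)C)(C(C)C)C(C)C | intermediate
19 | ethyl 5-methoxy-3-oxo-4-(Q-oxy)cyclohexa-1,4-diene-1-carboxylate (formed in the flask) | COc1cc([C@H]2O[Si](C(C)(C)C)(C(C)(C)C)OC[C@@H]2OC3=C(OC)CC(C(=O)OCC)=CC3=O)ccc1O[Si](C(C)C)(C(C)C)C(C)C | intermediate
20 | ethyl 3-hydroxy-5-methoxy-4-(Q-oxy)benzoate | COc1cc([C@H]2O[Si](C(C)(C)C)(C(C)(C)C)OC[C@@H]2Oc3c(O)cc(C(=O)OCC)cc3OC)ccc1O[Si](C(C)C)(C(C)C)C(C)C | intermediate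
21 | ethyl 3,5-dimethoxy-4-(Q-oxy)benzoate | COc1cc([C@H]2O[Si](C(C)(C)C)(C(C)(C)C)OC[C@@H]2Oc3c(OC)cc(C(=O)OCC)cc3OC)ccc1O[Si](C(C)C)(C(C)C)C(C)C | intermediate
22 | [3,5-dimethoxy-4-(Q-oxy)phenyl]methanol | COc1cc([C@H]2O[Si](C(C)(C)C)(C(C)(C)C)OC[C@@H]2Oc3c(OC)cc(CO)cc3OC)ccc1O[Si](C(C)C)(C(C)C)C(C)C | intermediate
23 | (1R,2S)-1-(4-hydroxy-3-methoxyphenyl)-2-[4-(hydroxymethyl)-2,6-dimethoxyphenoxy]propane-1,3-diol | COc1cc([C@@H](O)[C@H](CO)Oc2c(OC)cc(CO)cc2OC)ccc1O | target

## Step count and risks

Total step count: 13. Longest linear sequence: 11 steps (steps 1, 3, 4, 5, 6, 8, 9, 10, 11, 12, 13, from 1); steps 2 and 7 are one-step side branches.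

**Step 8 (key step).**
- What may go wrong: capture of the carbenoid by the hindered secondary hydroxyl may be too slow. Wolff ring contraction (the ketene then acylates the alcohol), insertion into traces of water, or a second insertion into the acidic enol O–H of the product would then take over.
- Fallback: it sets out from 10 and returns at 21; ring B arrives already aromatic, so steps 9 to 11 fall away. Mitsunobu reaction of 10 with 4-nitrobenzoic acid (PPh3, DIAD, THF) inverts C8 and gives (4R,5R)-2,2-di-tert-butyl-4-[3-methoxy-4-(triisopropylsilyloxy)phenyl]-1,3,2-dioxasilinan-5-yl 4-nitrobenzoate F1. K2CO3 in MeOH at 0 °C releases the cis alcohol (4R,5R)-2,2-di-tert-butyl-4-[3-methoxy-4-(triisopropylsilyloxy)phenyl]-1,3,2-dioxasilinan-5-ol F2. A second Mitsunobu reaction of F2 with commercial ethyl 4-hydroxy-3,5-dimethoxybenzoate inverts C8 again and gives 21.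

**Step 10.**
- What may go wrong: selenenylation may occur at more than one position, or cis to the ester so that the selenoxide lacks a syn hydrogen. Electrophilic selenium by-products may also attack the newly formed phenol.
- Fallback: it sets out from 15 and returns at 20, by Saegusa–Ito oxidation. LiN(i-Pr)2 and Me3SiCl give the silyl dienol ether ethyl 5-methoxy-4-(Q-oxy)-3-(trimethylsilyloxy)cyclohexa-2,4-diene-1-carboxylate F3. Pd(OAc)2 in MeCN (divalent palladium, beta-hydride elimination from the oxa-allyl complex) gives dienone 19, which tautomerises to 20.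

**Step 6.**
- What may go wrong: kinetic ring closure onto the C8 hydroxyl would give the five-membered 8,9-silylene and leave the benzylic hydroxyl free.
- Fallback: it sets out from 8 and returns at 10, with silicon attached to O7 before the diol is unmasked. t-Bu2SiHCl and imidazole give di-tert-butyl{(R)-[(4S)-2,2-dimethyl-1,3-dioxolan-4-yl][3-methoxy-4-(triisopropylsilyloxy)phenyl]methoxy}silane F4. Aqueous acetic acid removes the acetonide to give (2S,3R)-3-[(di-tert-butylsilyl)oxy]-3-[3-methoxy-4-(triisopropylsilyloxy)phenyl]propane-1,2-diol F5. Catalytic KOt-Bu in THF then closes the Si–H onto the primary hydroxyl with loss of H2; primary alcohol and six-membered ring are both favoured, giving 10.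

**Step 4.**
- What may go wrong: facial selectivity may be poor, since the acetal oxygens bind zinc only weakly and the open Felkin–Anh pathway leads to the threo epimer.

## Further compounds

F1 | step 8 | (4R,5R)-2,2-di-tert-butyl-4-[3-methoxy-4-(triisopropylsilyloxy)phenyl]-1,3,2-dioxasilinan-5-yl 4-nitrobenzoate | COc1cc([C@H]2O[Si](C(C)(C)C)(C(C)(C)C)OC[C@H]2OC(=O)c3ccc(cc3)[N+](=O)[O-])ccc1O[Si](C(C)C)(C(C)C)C(C)C
F2 | step 8 | (4R,5R)-2,2-di-tert-butyl-4-[3-methoxy-4-(triisopropylsilyloxy)phenyl]-1,3,2-dioxasilinan-5-ol | COc1cc([C@H]2O[Si](C(C)(C)C)(C(C)(C)C)OC[C@H]2O)ccc1O[Si](C(C)C)(C(C)C)C(C)C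
F3 | step 10 | ethyl 5-methoxy-4-(Q-oxy)-3-(trimethylsilyloxy)cyclohexa-2,4-diene-1-carboxylate | COc1cc([C@H]2O[Si](C(C)(C)C)(C(C)(C)C)OC[C@@H]2OC3=C(OC)CC(C(=O)OCC)C=C3O[Si](C)(C)C)ccc1O[Si](C(C)C)(C(C)C)C(C)C
F4 | step 6 | di-tert-butyl{(R)-[(4S)-2,2-dimethyl-1,3-dioxolan-4-yl][3-methoxy-4-(triisopropylsilyloxy)phenyl]methoxy}silane | COc1cc([C@@H](O[SiH](C(C)(C)C)C(C)(C)C)[C@@H]2COC(C)(C)O2)ccc1O[Si](C(C)C)(C(C)C)C(C)C
F5 | step 6 | (2S,3R)-3-[(di-tert-butylsilyl)oxy]-3-[3-methoxy-4-(triisopropylsilyloxy)phenyl]propane-1,2-diol | COc1cc([C@@H](O[SiH](C(C)(C)C)C(C)(C)C)[C@@H](O)CO)ccc1O[Si](C(C)C)(C(C)C)C(C)C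
A1 | alternative 1 | (1R,2S,3E)-2-{4-[(tert-butyldimethylsilyloxy)methyl]-2,6-dimethoxyphenoxy}-1-[3-methoxy-4-(triisopropylsilyloxy)phenyl]pent-3-en-1-ol | COc1cc([C@@H](O)[C@H](/C=C/C)Oc2c(OC)cc(CO[Si](C)(C)C(C)(C)C)cc2OC)ccc1O[Si](C(C)C)(C(C)C)C(C)C
A2 | alternative 1 | {4-[({(2R,3E)-4-{4-[(tert-butyldimethylsilyloxy)methyl]-2,6-dimethoxyphenoxy}but-3-en-2-yl}oxy)methyl]-2-methoxyphenoxy}triisopropylsilane | COc1cc(CO[C@H](C)/C=C/Oc2c(OC)cc(CO[Si](C)(C)C(C)(C)C)cc2OC)ccc1O[Si](C(C)C)(C(C)C)C(C)C
A3 | alternative 2 | ethyl (2R,3R)-3-[4-(benzyloxy)-3-methoxyphenyl]-2-[2,6-dimethoxy-4-(methoxycarbonyl)phenoxy]-3-hydroxypropanoate | COc1cc([C@@H](O)[C@H](C(=O)OCC)Oc2c(OC)cc(C(=O)OC)cc2OC)ccc1OCc1ccccc1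
A4 | alternative 2 | ethyl 3-[4-(benzyloxy)-3-methoxyphenyl]-2-[2,6-dimethoxy-4-(methoxycarbonyl)phenoxy]-3-oxopropanoate (racemic) | COc1cc(C(=O)C(C(=O)OCC)Oc2c(OC)cc(C(=O)OC)cc2OC)ccc1OCc1ccccc1
A5 | alternative 3 | (1R,2S)-1-[4-(benzyloxy)-3-methoxyphenyl]-3-(tert-butyldimethylsilyloxy)-2-{4-[(tert-butyldimethylsilyloxy)methyl]-2,6-dimethoxyphenoxy}propan-1-ol | COc1cc([C@@H](O)[C@H](CO[Si](C)(C)C(C)(C)C)Oc2c(OC)cc(CO[Si](C)(C)C(C)(C)C)cc2OC)ccc1OCc1ccccc1
A6 | alternative 3 | (Z)-1-[4-(benzyloxy)-3-methoxyphenyl]-3-(tert-butyldimethylsilyloxy)-2-{4-[(tert-butyldimethylsilyloxy)methyl]-2,6-dimethoxyphenoxy}prop-1-ene | COc1cc(/C=C(/CO[Si](C)(C)C(C)(C)C)Oc2c(OC)cc(CO[Si](C)(C)C(C)(C)C)cc2OC)ccc1OCc1ccccc1
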